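## The problem

The target 14 is a (2S)-flavanone. Ring A is a phloroglucinol-type ring with free hydroxyls at C5 and C7 and a prenyl group at C8. Ring B carries a 4'-methoxy group and a 3-methylbut-3-enyl chain at C3'. C2 is the only stereocentre, so nothing in the molecule can set it and it must be bought or made by a catalyst. It is also fragile: as a β-aryloxy ketone it opens by retro-oxa-Michael reaction under base, and as a benzylic ether para to the 4'-methoxy group it can ionise under acid. Ring A offers two nucleophilic CH positions, C6 and C8, and electrophilic prenylation does not separate them cleanly and also attacks oxygen. The side chains add limits: a prenyl group ortho to the 7-OH closes to a dimethylchroman under acid, and the 1,1-disubstituted alkene on ring B migrates under acid or metal hydrides. The feature that opens the problem is that C8 is para to O5. The ortho neighbours of C5 are the ring-fusion carbon C4a and the CH carbon C6, and O5 sits peri to the C4 carbonyl, where a lanthanide can chelate. A prenyl group placed on O5 can therefore shift only to C6, and from there by a second shift to C8, where it arrives with normal prenyl connectivity. Hesperidin 1 already holds the (2S) centre, the 5-OH, a masked O7, the 4'-methoxy group and a 3'-OH at the carbon where the chain must go.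

## Retrosynthesis

**O7–acetyl (14 from 13).** The last cut is the acetyl group on O7. The acetate is kept to the end because it steers the key step and because it can be removed at near-neutral pH. The forward step must not open ring C or let the C8 prenyl group cyclise onto the new 7-OH.

**C8–CH2 (13 from 10, key disconnection).** The bond between C8 and the prenyl CH2 is cut and the prenyl group is returned to O5, giving ether 10. Direct C-prenylation of a 5,7-dihydroxyflavanone would give C6, C8 and O products and needs base. A Claisen shift from an O7 1,1-dimethylallyl ether has two open ortho positions. From O5 there is only one, and the onward Cope shift ends at C8. The precursor 10 lacks only this one C–C bond. The forward step has to favour the Cope shift of the ortho-dienone 11 over its tautomerisation, pass through the para-dienone 12, and leave C2 and both alkenes untouched.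

**O5–CH2 (10 from 8 and 9).** The ether bond is cut to phenol 8 and prenol 9. A Mitsunobu reaction is preferred to alkylation with prenyl bromide and carbonate because it is base-free. In 8 the 5-OH is the only free phenol, so no site question arises.

**C3'–CH2 (8 from 5 and 7; 7 from 6).** The chain is cut at the aryl–alkyl bond to aryl triflate 5 and alkylzinc reagent 7, made from bromide 6. Negishi coupling is chosen over a Suzuki coupling because it needs no base. It is placed before the O5 prenylation because zerovalent palladium could ionise an aryl prenyl ether such as 10. Friedel–Crafts alkylation of ring B would give neither the position nor the intact alkene. The forward step must outrun β-hydride elimination and spare the acetate.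

**O7–acetyl, glycoside, O3'–triflyl (5 from 4, 4 from 2 via 3, 2 from 1).** Acetate 5 comes from diol 4 by acylation of the unchelated 7-OH. Diol 4 comes from glycoside 2 by acid hydrolysis, through the glucoside 3. Triflate 2 comes from hesperidin 1 by sulfonylation of the 3'-phenol. The order matters. In the aglycone the 7-OH is the most acidic phenol and would be triflated first. In 1 the rutinoside protects O7 and the 5-OH is chelated, so the 3'-OH is the only reactive phenol. The triflate also makes ring B electron-poor during the hot acid step, which disfavours ionisation at C2.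

## Roads not taken

**Alternative 1:** Ring C is cut at C4a–C4, C4–C3 and O1–C2, giving the ring A iodophenol A2, carbon monoxide and the ring B arylalkyne A3. In the forward sense PdCl2(PPh3)2, a divalent palladium precatalyst reduced in the flask to zerovalent palladium, inserts into the C–I bond of A2. CO insertion and coupling with A3 give an ynone, which Et2NH closes to flavone A1. An enantioselective 1,4-hydride addition and removal of both methoxymethyl groups would follow.
- Merits: three components join in one flask, the route is fully convergent, and it is independent of a natural source, so analogues are easy.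
- Weak points: A1 is flat, so C2 must be made by asymmetric conjugate reduction at a doubly substituted vinylogous-ester carbon. Hydrogenation catalysts able to reduce flavones would also threaten the prenyl and isopentenyl alkenes. A2 carries the same C6/C8 prenyl problem and needs its own multistep synthesis. The acetals must come off with acid after both alkenes are in place.
- Comparison: this road is better in convergence and does not inherit the epimeric purity of a glycoside. The chosen plan sets against this that C2 is never created, no acid meets the alkenes, and the route is clearly shorter once A2 and A3 are counted.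

**Alternative 2:** The C2–C1' bond is cut, giving chromone A5 and arylboronic acid A6. A chiral monovalent rhodium catalyst, [RhCl(C2H4)2]2 with a chiral diene and aqueous KOH, would transfer the aryl group to C2 of A5 and give the protected flavanone A4.
- Merits: this is the most direct catalytic way to the stereocentre, it is convergent, the reaction type is well established for chromones, and A4 is one deprotection from the target.
- Weak points: the flavanone product sits in aqueous hydroxide, where retro-oxa-Michael opening can erode C2. A5 is an electron-rich acceptor, crowded at C5 and C8. A6 is electron-rich and prone to protodeboronation. The final acid step puts the prenyl group next to a freed 7-OH. A5 still needs a regiocontrolled C8 prenylation, so that problem is moved, not solved.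
- Comparison: for stereocontrol this road is at least as good, because the enantiomeric purity is set by the catalyst and not inherited. The chosen plan answers with no chiral catalyst, a cheap starting material, C8 regiochemistry settled by the bond-forming step itself, and a neutral end game.

**Alternative 3:** The C2–C3 bond is cut, leading back to the racemic enol acetal A8. A chiral Lewis acid (a silylium imidodiphosphorimidate ion pair, or MeAl(O2C20H12)) would ionise the C2–O3 bond. The resulting enolate carbon would add to the aryl-stabilised oxocarbenium ion and close ring C as the bis-silyl flavanone A7.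
- Merits: it is stereoconvergent, so a racemic precursor gives one enantiomer, and the C–C bond and ring C form in one step.
- Weak points: A8 is hydrolytically fragile and needs a titanium methylenation (Cp2TiMe2) of an ester-type carbonyl. A strongly Lewis-acidic catalyst would meet two nucleophilic alkenes and an electron-rich ring A. The long-lived 4-methoxyphenyl oxocarbenium ion invites racemic recombination. The 5-silyloxy group crowds the forming carbonyl. Fluoride deprotection is basic enough to endanger ring C.
- Comparison: this is the most elegant stereochemical idea and could be short after A8. It carries two open research questions, the asymmetric step on this substitution pattern and its tolerance of the alkenes. The chosen plan needs no new method.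

Key step: step 7

Assumption: hesperidin is used as its (2S) epimer. Because the sugar makes the two C2 epimers diastereomers, a lot carrying some (2R) epimer would be purified by crystallisation before step 1.

## Route

Step 1
Reactants: 1 hesperidin, the 7-O-[α-L-rhamnopyranosyl-(1→6)-β-D-glucopyranoside] of (2S)-hesperetin
Product: 2 hesperidin 3'-O-triflate, (2S)-5-hydroxy-2-[4-methoxy-3-(trifluoromethanesulfonyloxy)phenyl]-7-(rutinosyloxy)chroman-4-one
Conditions: PhNTf2 (1.1 equiv), Et3N (2 equiv), DMF, 0 °C to rt
Reagents that add atoms: N-phenylbis(trifluoromethanesulfonimide), O=S(=O)(N(c1ccccc1)S(=O)(=O)C(F)(F)F)C(F)(F)F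
Why: Phenol triflation with a mild triflyl donor that reacts with aryloxides and not with the six secondary sugar hydroxyls (hesperidin has no primary one); O7 is glycosylated and the 5-OH is chelated to the C4 carbonyl, so the 3'-phenol should be the only site, and Et3N is too weak a base to open ring C.

Step 2
Reactants: 2 hesperidin 3'-O-triflate
Product: 4 (2S)-5,7-dihydroxy-2-[4-methoxy-3-(trifluoromethanesulfonyloxy)phenyl]chroman-4-one (hesperetin 3'-O-triflate), via 7-O-glucoside triflate 3 (not isolated)
Conditions: 2 M aq HCl–1,4-dioxane (1:1), 90 °C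
Reagents that add atoms: none
Why: Acid-catalysed glycoside hydrolysis, in which the 6-deoxy sugar acetal should cleave first and the aryl glucoside second; aryl triflates resist aqueous acid, and the electron-withdrawing triflate on ring B disfavours benzylic C2–O1 ionisation, so the (2S) centre should hold.

Step 3
Reactants: 4 hesperetin 3'-O-triflate
Product: 5 (2S)-7-acetoxy-5-hydroxy-2-[4-methoxy-3-(trifluoromethanesulfonyloxy)phenyl]chroman-4-one
Conditions: Ac2O (1.05 equiv), pyridine, CH2Cl2, 0 °C
Reagents that add atoms: acetic anhydride, CC(=O)OC(C)=O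
Why: Selective O-acylation: the free 7-phenol reacts at 0 °C while the 5-OH stays locked in its hydrogen bond to the C4 carbonyl, and one equivalent of anhydride keeps the reaction at the monoacetate.

Step 4
Reactants: 6 4-bromo-2-methylbut-1-ene
Product: 7 (3-methylbut-3-en-1-yl)zinc bromide, as a THF solution with LiCl
Conditions: Zn dust (activated with BrCH2CH2Br and Me3SiCl), LiCl, THF, 50 °C
Reagents that add atoms: zinc, [Zn]
Why: LiCl-assisted direct insertion of zinc into a primary alkyl bromide; the homoallylic zinc species has no favourable cyclisation path and is mild enough to tolerate the ester and ketone it meets in step 5.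

Step 5
Reactants: 5 (2S)-7-acetoxy-5-hydroxyflavanone 3'-O-triflate; 7 (3-methylbut-3-en-1-yl)zinc bromide
Product: 8 (2S)-7-acetoxy-5-hydroxy-2-[4-methoxy-3-(3-methylbut-3-en-1-yl)phenyl]chroman-4-one
Conditions: PdCl2(dppf) (5 mol %; dppf = 1,1'-bis(diphenylphosphino)ferrocene), 7 (2.5 equiv), THF, 55 °C
Reagents that add atoms: none
Why: Negishi sp2–sp3 coupling: the aryl triflate adds oxidatively to zerovalent palladium, the alkyl group is transferred from zinc, and reductive elimination from the wide-bite-angle dppf complex should outrun β-hydride loss; no base is present, RZnBr leaves the acetate and ketone alone, and the excess reagent covers deprotonation of the 5-OH.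

Step 6
Reactants: 8 (2S)-7-acetoxy-5-hydroxy-3'-(3-methylbut-3-enyl)-4'-methoxyflavanone; 9 3-methylbut-2-en-1-ol (prenol)
Product: 10 (2S)-7-acetoxy-2-[4-methoxy-3-(3-methylbut-3-en-1-yl)phenyl]-5-[(3-methylbut-2-en-1-yl)oxy]chroman-4-one
Conditions: PPh3 (1.5 equiv), DIAD (1.5 equiv), THF, 0 °C to rt
Reagents that add atoms: none
Why: Mitsunobu etherification of the only free phenol with a primary allylic alcohol; substitution at the CH2 gives the unrearranged prenyl ether, and the neutral medium protects ring C, the C2 centre and the 7-acetate.

Step 7
Reactants: 10 (2S)-7-acetoxy-5-(prenyloxy)flavanone with the complete ring B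
Product: 13 (2S)-7-acetoxy-5-hydroxy-2-[4-methoxy-3-(3-methylbut-3-en-1-yl)phenyl]-8-(3-methylbut-2-en-1-yl)chroman-4-one, via C6 ortho-dienone 11 (not isolated), via C8 para-dienone 12 (not isolated)
Conditions: Eu(fod)3 [europium tris(6,6,7,7,8,8,8-heptafluoro-2,2-dimethyl-3,5-octanedionate)] (10 mol %), CHCl3 (acid-free), 60 °C
Reagents that add atoms: none
Why: Trivalent europium in Eu(fod)3 binds the C4 carbonyl and the ether oxygen O5 as a six-membered chelate, weakens the O5–CH2 bond and triggers an aromatic Claisen [3,3] shift that delivers the tertiary prenyl terminus to C6, the only ortho carbon bearing hydrogen (C4a is the ring fusion), giving dienone 11. In 11 the new quaternary carbon is wedged between the C5 carbonyl and the acetoxy-bearing C7, and the 1,5-diene C8=C7–C6–CMe2–CH=CH2 relieves this strain by a Cope [3,3] shift that forms the C8–CH2 bond and restores normal prenyl connectivity in dienone 12. Proton transfer from C8 to O5 then gives the chelated phenol 13. The closest known reaction type is the europium-catalysed para-Claisen–Cope rearrangement of 5-O-prenyl-7-O-acylflavanones. No ring is closed and no stereocentre is created: the sp3 centres at C6 of 11 and C8 of 12 vanish on aromatisation, and C2 is a spectator. The selectivity required is C8 over C6, that is, Cope migration of 11 faster than its tautomerisation to a 6-(1,1-dimethylallyl)phenol; the 7-acetate should secure this by removing the acidic 7-OH that could relay the proton and by adding to the crowding at C6, and the aprotic medium with a Lewis acid that has no acidic proton offers no shuttle for the C6-to-O5 hydrogen shift. Catalysis allows 60 °C in place of about 200 °C, so the isopentenyl chain, the acetate and the configuration at C2 should survive.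

Step 8
Reactants: 13 (2S)-7-acetoxy-5-hydroxy-8-prenylflavanone with the complete ring B
Product: 14 (2S)-5,7-dihydroxy-2-[4-methoxy-3-(3-methylbut-3-en-1-yl)phenyl]-8-(3-methylbut-2-en-1-yl)chroman-4-one
Conditions: NH4OAc (excess), MeOH–H2O (4:1), rt
Reagents that add atoms: none
Why: NH4OAc-mediated methanolysis of an aryl acetate at near-neutral pH, with the acetyl group passing to methanol; the medium is neither basic enough for retro-oxa-Michael opening at C2 nor acidic enough to cyclise the prenyl group onto O7 or move the 1,1-disubstituted double bond.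

## Compound list

1 | hesperidin, (2S)-hesperetin 7-O-rutinoside | COc1ccc([C@@H]2CC(=O)c3c(O)cc(O[C@@H]4O[C@H](CO[C@@H]5O[C@@H](C)[C@H](O)[C@@H](O)[C@H]5O)[C@@H](O)[C@H](O)[C@H]4O)cc3O2)cc1O | starting material
2 | hesperidin 3'-O-triflate | COc1ccc([C@@H]2CC(=O)c3c(O)cc(O[C@@H]4O[C@H](CO[C@@H]5O[C@@H](C)[C@H](O)[C@@H](O)[C@H]5O)[C@@H](O)[C@H](O)[C@H]4O)cc3O2)cc1OS(=O)(=O)C(F)(F)F | intermediate
3 | (2S)-hesperetin 7-O-β-D-glucoside 3'-O-triflate (not isolated) | COc1ccc([C@@H]2CC(=O)c3c(O)cc(O[C@@H]4O[C@H](CO)[C@@H](O)[C@H](O)[C@H]4O)cc3O2)cc1OS(=O)(=O)C(F)(F)F | intermediate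
4 | (2S)-5,7-dihydroxy-2-[4-methoxy-3-(trifluoromethanesulfonyloxy)phenyl]chroman-4-one | COc1ccc([C@@H]2CC(=O)c3c(O)cc(O)cc3O2)cc1OS(=O)(=O)C(F)(F)F | intermediate
5 | (2S)-7-acetoxy-5-hydroxy-2-[4-methoxy-3-(trifluoromethanesulfonyloxy)phenyl]chroman-4-one | COc1ccc([C@@H]2CC(=O)c3c(O)cc(OC(C)=O)cc3O2)cc1OS(=O)(=O)C(F)(F)F | intermediate
6 | 4-bromo-2-methylbut-1-ene | C=C(C)CCBr | starting material
7 | (3-methylbut-3-en-1-yl)zinc bromide | C=C(C)CC[Zn]Br | intermediate
8 | (2S)-7-acetoxy-5-hydroxy-2-[4-methoxy-3-(3-methylbut-3-en-1-yl)phenyl]chroman-4-one | C=C(C)CCc1cc([C@@H]2CC(=O)c3c(O)cc(OC(C)=O)cc3O2)ccc1OC | intermediate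
9 | 3-methylbut-2-en-1-ol (prenol) | CC(C)=CCO | starting material
10 | (2S)-7-acetoxy-2-[4-methoxy-3-(3-methylbut-3-en-1-yl)phenyl]-5-[(3-methylbut-2-en-1-yl)oxy]chroman-4-one | C=C(C)CCc1cc([C@@H]2CC(=O)c3c(OCC=C(C)C)cc(OC(C)=O)cc3O2)ccc1OC | intermediate
11 | (2S)-7-acetoxy-2-[4-methoxy-3-(3-methylbut-3-en-1-yl)phenyl]-6-(2-methylbut-3-en-2-yl)-2,3-dihydro-4H-chromene-4,5(6H)-dione, C6 ortho-dienone, either configuration at C6 (not isolated) | C=C(C)CCc1cc([C@@H]2CC(=O)C3=C(O2)C=C(OC(C)=O)C(C(C)(C)C=C)C3=O)ccc1OC | intermediate
12 | (2S)-7-acetoxy-2-[4-methoxy-3-(3-methylbut-3-en-1-yl)phenyl]-8-(3-methylbut-2-en-1-yl)-2,3-dihydro-4H-chromene-4,5(8H)-dione, C8 para-dienone, either configuration at C8 (not isolated) | C=C(C)CCc1cc([C@@H]2CC(=O)C3=C(O2)C(CC=C(C)C)C(OC(C)=O)=CC3=O)ccc1OC | intermediate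
13 | (2S)-7-acetoxy-5-hydroxy-2-[4-methoxy-3-(3-methylbut-3-en-1-yl)phenyl]-8-(3-methylbut-2-en-1-yl)chroman-4-one | C=C(C)CCc1cc([C@@H]2CC(=O)c3c(O)cc(OC(C)=O)c(CC=C(C)C)c3O2)ccc1OC | intermediate
14 | (2S)-5,7-dihydroxy-2-[4-methoxy-3-(3-methylbut-3-en-1-yl)phenyl]-8-(3-methylbut-2-en-1-yl)chroman-4-one | C=C(C)CCc1cc([C@@H]2CC(=O)c3c(O)cc(O)c(CC=C(C)C)c3O2)ccc1OC | target

## Step count and risks

Total: 8 steps. Longest linear sequence: 7 steps from hesperidin 1 (steps 1, 2, 3, 5, 6, 7, 8); step 4 prepares the zinc reagent.

**Step 7 (key step).** Three things could go wrong.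
- Dienone 11 may tautomerise before the Cope shift, so that the allyl group stays at C6 in its 1,1-dimethylallyl form.
- The Lewis acid may promote reversible C2–O1 ionisation, helped by the electron-rich ring B, and erode the configuration at C2.
- Adventitious acid may move the 1,1-disubstituted double bond.

Fallback: the rearrangement is moved in front of the cross-coupling, so that ring B is electron-poor and alkene-free when it meets the Lewis acid or heat. Setting out from triflate 5, Mitsunobu etherification with prenol 9 would give (2S)-7-acetoxy-5-(prenyloxy)flavanone 3'-O-triflate F1. Eu(fod)3 in CHCl3 at 60 °C, or failing that plain heating in N,N-diethylaniline, would carry it through the C6 ortho-dienone triflate F2 and the C8 para-dienone triflate F3 to (2S)-7-acetoxy-5-hydroxy-8-prenylflavanone 3'-O-triflate F4. Negishi coupling of F4 with zinc reagent 7 under PdCl2(dppf) returns to the route at 13.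

**Step 1.** Sulfonylation may spill over to the chelated 5-OH or a sugar hydroxyl, conversion may stall because 1 dissolves poorly, or the amine base may slowly epimerise C2 in the glycoside. Fallback: the sugar is removed first and O7 is re-masked by acylation. Setting out from 1, hydrolysis in 2 M aqueous HCl–1,4-dioxane at 90 °C would pass through hesperetin 7-O-β-D-glucoside F5 to (2S)-hesperetin F6. One equivalent each of Ac2O and Et3N in THF at −20 °C should acylate the most acidic phenol and give 7-O-acetylhesperetin F7. Triflation of the remaining unchelated 3'-phenol with PhNTf2 and Et3N returns to the route at 5.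

**Step 5.** The alkylpalladium intermediate may undergo β-hydride elimination, which is favoured here because it would release a conjugated diene. That would reduce the triflate, and the resulting palladium hydride could move the chain double bond. The 5-OH also consumes zinc reagent by protonolysis. Fallback: the alkyl group is delivered from boron. Setting out from bromide 6, magnesium in THF would give (3-methylbut-3-en-1-yl)magnesium bromide F8. B-Methoxy-9-borabicyclo[3.3.1]nonane captures it as the bromomagnesium B-methoxy-B-(3-methylbut-3-en-1-yl) borate F9. F9 transfers its primary alkyl group to triflate 5 under PdCl2(dppf) in THF–DMF at 65 °C without added base (the base-free variant of the B-alkyl Suzuki–Miyaura coupling), returning to the route at 8.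

**Step 8.** Acetyl transfer may stall, and long exposure of the free 5,7-dihydroxyflavanone to the ammonium salt may slowly open ring C and erode C2. Fallback: biocatalytic alcoholysis. Setting out from 13, immobilised Candida antarctica lipase B with n-butanol in tert-butyl methyl ether at 40 °C would transfer the acetyl group to butanol at neutral pH and return to the route at 14. No new compound is made.

## Further compounds

F1 | step 7 | (2S)-7-acetoxy-2-[4-methoxy-3-(trifluoromethanesulfonyloxy)phenyl]-5-[(3-methylbut-2-en-1-yl)oxy]chroman-4-one | COc1ccc([C@@H]2CC(=O)c3c(OCC=C(C)C)cc(OC(C)=O)cc3O2)cc1OS(=O)(=O)C(F)(F)F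
F2 | step 7 | (2S)-7-acetoxy-2-[4-methoxy-3-(trifluoromethanesulfonyloxy)phenyl]-6-(2-methylbut-3-en-2-yl)-2,3-dihydro-4H-chromene-4,5(6H)-dione, C6 ortho-dienone triflate | COc1ccc([C@@H]2CC(=O)C3=C(O2)C=C(OC(C)=O)C(C(C)(C)C=C)C3=O)cc1OS(=O)(=O)C(F)(F)F
F3 | step 7 | (2S)-7-acetoxy-2-[4-methoxy-3-(trifluoromethanesulfonyloxy)phenyl]-8-(3-methylbut-2-en-1-yl)-2,3-dihydro-4H-chromene-4,5(8H)-dione, C8 para-dienone triflate | COc1ccc([C@@H]2CC(=O)C3=C(O2)C(CC=C(C)C)C(OC(C)=O)=CC3=O)cc1OS(=O)(=O)C(F)(F)F
F4 | step 7 | (2S)-7-acetoxy-5-hydroxy-2-[4-methoxy-3-(trifluoromethanesulfonyloxy)phenyl]-8-(3-methylbut-2-en-1-yl)chroman-4-one | COc1ccc([C@@H]2CC(=O)c3c(O)cc(OC(C)=O)c(CC=C(C)C)c3O2)cc1OS(=O)(=O)C(F)(F)F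
F5 | step 1 | (2S)-hesperetin 7-O-β-D-glucoside | COc1ccc([C@@H]2CC(=O)c3c(O)cc(O[C@@H]4O[C@H](CO)[C@@H](O)[C@H](O)[C@H]4O)cc3O2)cc1O
F6 | step 1 | (2S)-hesperetin, (2S)-5,7-dihydroxy-2-(3-hydroxy-4-methoxyphenyl)chroman-4-one | COc1ccc([C@@H]2CC(=O)c3c(O)cc(O)cc3O2)cc1O
F7 | step 1 | (2S)-7-acetoxy-5-hydroxy-2-(3-hydroxy-4-methoxyphenyl)chroman-4-one | COc1ccc([C@@H]2CC(=O)c3c(O)cc(OC(C)=O)cc3O2)cc1O
F8 | step 5 | (3-methylbut-3-en-1-yl)magnesium bromide | C=C(C)CC[Mg]Br
F9 | step 5 | bromomagnesium 9-methoxy-9-(3-methylbut-3-en-1-yl)-9-boranuidabicyclo[3.3.1]nonane | C=C(C)CC[B-]1(OC)C2CCCC1CCC2.[Mg+]Br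
F0 | step 8 | none | none
A1 | alternative 1 | 5,7-bis(methoxymethoxy)-2-[4-methoxy-3-(3-methylbut-3-en-1-yl)phenyl]-8-(3-methylbut-2-en-1-yl)-4H-chromen-4-one | C=C(C)CCc1cc(-c2cc(=O)c3c(OCOC)cc(OCOC)c(CC=C(C)C)c3o2)ccc1OC
A2 | alternative 1 | 2-iodo-3,5-bis(methoxymethoxy)-6-(3-methylbut-2-en-1-yl)phenol | Oc1c(I)c(OCOC)cc(OCOC)c1CC=C(C)C
A3 | alternative 1 | 4-ethynyl-1-methoxy-2-(3-methylbut-3-en-1-yl)benzene | C#Cc1ccc(OC)c(CCC(C)=C)c1
A4 | alternative 2 | (2S)-5,7-bis(methoxymethoxy)-2-[4-methoxy-3-(3-methylbut-3-en-1-yl)phenyl]-8-(3-methylbut-2-en-1-yl)chroman-4-one | C=C(C)CCc1cc([C@@H]2CC(=O)c3c(OCOC)cc(OCOC)c(CC=C(C)C)c3O2)ccc1OC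
A5 | alternative 2 | 5,7-bis(methoxymethoxy)-8-(3-methylbut-2-en-1-yl)-4H-chromen-4-one | O=c1ccoc2c(CC=C(C)C)c(OCOC)cc(OCOC)c12
A6 | alternative 2 | [4-methoxy-3-(3-methylbut-3-en-1-yl)phenyl]boronic acid | C=C(C)CCc1cc(B(O)O)ccc1OC
A7 | alternative 3 | (2S)-2-[4-methoxy-3-(3-methylbut-3-en-1-yl)phenyl]-8-(3-methylbut-2-en-1-yl)-5,7-bis(triisopropylsilyloxy)chroman-4-one | C=C(C)CCc1cc([C@@H]2CC(=O)c3c(O[Si](C(C)C)(C(C)C)C(C)C)cc(O[Si](C(C)C)(C(C)C)C(C)C)c(CC=C(C)C)c3O2)ccc1OC
A8 | alternative 3 | racemic 2-[4-methoxy-3-(3-methylbut-3-en-1-yl)phenyl]-4-methylidene-8-(3-methylbut-2-en-1-yl)-5,7-bis(triisopropylsilyloxy)-4H-1,3-benzodioxine | C=C1OC(c2ccc(OC)c(CCC(C)=C)c2)Oc2c(CC=C(C)C)c(O[Si](C(C)C)(C(C)C)C(C)C)cc(O[Si](C(C)C)(C(C)C)C(C)C)c21
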